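## The problem

The target is a 1-aryltetralin. Ring A (C1–C6, methoxy on C3 and C5, free hydroxyl on C4) is fused through C1 and C2 to the carbocyclic ring B (C1–C2–C7'–C8'–C8–C7). Ring B carries the guaiacyl ring C on C7' and the methyl carbons C9' on C8' and C9 on C8. It holds three contiguous stereocentres (7'R, 8'R, 8R), with the aryl group trans to the C8' methyl and the two methyls cis. No heteroatom on ring B can relay stereochemistry, so the relative configuration must come from the ring-forming event and from the conformational bias of the ring, and the absolute configuration from an external chiral controller. One bias is built in: the C3 methoxy lies peri to C7' and pushes the aryl group pseudoaxial, which makes a trans C8' methyl axial on the opposite face, where it can shield one face of a trigonal C8. The sensitive parts are the two electron-rich phenols (para to C1 on ring A, para to C7' on ring C), which invite oxidation, and the doubly benzylic C7'–H. Both phenols are therefore carried as ethers that can be removed without acid or oxidant. The feature that opens the structure to a cycloaddition is that C7 and C7' are benzylic carbons on the adjacent ring A positions C1 and C2, the two termini of an ortho-quinodimethane, while C8 and C8', each bearing one methyl carbon, form a two-carbon dienophile. A carbonyl group at C7 is enough to generate that diene with light, and its oxygen can be discarded afterwards.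

## Retrosynthesis

**18 ⇒ 17.** The two C–H bonds across C7–C8 and the two O–benzyl bonds of target 18 are cut, giving the 1,2-dihydronaphthalene 17 with a C7=C8 double bond. A trans dienophile delivers the C8 substituent trans to the C8' methyl, whereas 18 needs them cis, so C8 has to be re-set in any case. A Z-dienophile reacting exo would give the right pattern directly, but it fights both the endo preference and the low reactivity of Z-enoyl imides. Making C8 trigonal erases the wrong configuration and lets the axial C8' methyl choose the face. The forward reaction must add hydrogen anti to that methyl without double-bond migration, and cleave both benzyl ethers in the same flask.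

**17 ⇒ 15 ⇒ 13 ⇒ 12.** These are functional-group changes at the two handles left by the ring-forming step. The C9–H bond of 17 is traced to the C9–O bond of allylic alcohol 15 (through sulfonate 16). Alcohol 15 is traced to the unsaturated imide 13 (through enal 14), and the C7=C8 bond of 13 to the β-hydroxy imide 12 by loss of water. Dehydrating before reduction is preferred to deoxygenating C7 directly, because it removes the C7 and C8 stereocentres of 12 in one operation and conjugates the alkene with ring A. The forward steps must leave C7' and C8' untouched and must reduce the imide carbonyl in the 1,2-sense.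

**12 ⇒ 6 + 10 (through 11).** Ring B is opened at C7–C8 and C7'–C8'. Other ring B cuts (C2–C7' by arylation, C8–C8' by coupling) would leave an open chain whose stereocentres have to be built one by one. This cut removes the ring and all four stereocentres of 12 together, and leads to two flat, achiral pieces: the 2-benzylbenzaldehyde 6 and the crotonoyl imide 10. The diene is the photodienol 11 formed from 6 by light. The forward reaction has to control four things:
- regiochemistry: the hydroxyl-bearing terminus must bond to the acyl-bearing carbon;
- endo addition;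
- transfer of the E geometry of 10 into the 7',8'-trans relationship;
- selection of one diene/dienophile face pair by a chiral titanium Lewis acid that binds both partners.

**6 ⇒ 2 + 5 (from 4).** The aryl–CH2 bond C2–C7' is cut. Cutting the other aryl–CH2 bond would need a benzylic metal ortho to the aldehyde. Electrophilic benzylation of ring A is not an option, since the only free positions are deactivated by the formyl group. The cut gives the ortho-bromoaldehyde 2 and the benzylic zinc reagent 5, made in the flask from chloride 4. The forward cross-coupling must tolerate the free aldehyde and a bromide flanked by two ortho substituents.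

**2 ⇒ 1; 4 ⇒ 3; 10 ⇒ 7 + 8 (through 9).** The C2–Br bond of 2 comes from bromination of the symmetrical aldehyde 1, whose only two free positions are equivalent. The C–Cl bond of 4 comes from benzylic alcohol 3. The N–acyl bond of 10 comes from oxazolidinone 7 (as its lithium salt 9) and acid chloride 8. Compounds 1, 3, 7 and 8 are catalogue materials; 1 and 3 already carry the benzyl ethers that stay on until the last step.

## Roads not taken

**Alternative 1:** The cut is at C8–C8' and C2–C7'. It returns a sinapate and a ferulate unit joined on a C2-symmetric diol tether (the enantiomer appropriate for 7'R) as the mixed diester A1. In the forward direction, one-electron oxidation of both phenols would couple the two β-carbons; the re-aromatised syringyl ring would then attack C7' of the oxidised guaiacyl unit, closing ring B and a ten-membered dilactone in A2.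
- Merits: cheap cinnamate building blocks, no phenol protection, two skeletal bonds and ring B in one flask, and a tether that can pass its chirality to C7' and C8'.
- Weak points: phenoxy radicals also couple through oxygen and through ring carbons, and the tether only biases this. After β–β coupling either ring can attack the other unit, which would swap the substitution patterns of rings A and C. A2 carries both C9 and C9' as carboxyl carbons, so two carbons must be reduced to methyl and the phenols protected for that. C8 is still trigonal in A2, so the same late hydrogenation question remains.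
- Comparison: this road reaches the skeleton in fewer steps and needs no photochemical equipment, which is a real advantage. The chosen plan sets against it an unambiguous assignment of rings A and C (ring A is the aldehyde ring of 6), a dienophile that brings C9' in as a methyl group, and only one carboxyl-level carbon to reduce.

**Alternative 2:** The cut is at C1–C2 and C3–C4 of ring A. It returns the open-chain furyl bromoalkyne A3, in which C7', C8' and C8 are already in place. Heating would add the 4-methoxyfuran across the tethered bromoalkyne; the oxygen-bridged adduct opens to the C4 phenol and gives tetralin A4 with rings A and B formed together.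
- Merits: a thermal, intramolecular step with no arene regiochemistry to settle. All three stereocentres are fixed before ring closure, so no late facial selectivity is needed. In this respect it is better than the chosen plan.
- Weak points: A3 needs three contiguous stereocentres built on an acyclic chain, one of them (C7') benzylic and propargylic and therefore easily epimerised. The alkoxyfuran is sensitive to acid and air. A4 carries bromine where the C3 methoxy belongs, so a C–O coupling is still needed at a position squeezed between the C4 hydroxyl and the peri aryl group.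
- Comparison: the chosen plan accepts one late stereochemical gamble at C8. In return it has two flat precursors, ring A oxygenation complete from the start, and a total of nine steps.

**Alternative 3:** The cut is at C1–C6, C2–C3, C3–C4 and C5–C6. Ring A is built last from the cyclohexenyl diazo ketone A5 and methoxyethyne A6. Irradiation triggers a Wolff rearrangement, then (2+2) addition of A6, four-electron ring opening and six-electron ring closure to the phenol A7.
- Merits: regiocontrolled arene construction on a ring B whose stereocentres can be set on a cyclohexene, so C8 again does not depend on a late hydrogenation.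
- Weak points: A7 has no oxygen on C4. It would have to be introduced between the C3 hydroxyl and the C5 methoxy by a late phenol oxidation, followed by selective methylation of one of two adjacent hydroxyls. A5 is itself a multi-step target, and its C7' centre is allylic, benzylic and γ to the ketone, so it is open to epimerisation. A6 is volatile and unstable. The key step is also photochemical, so nothing is gained operationally.
- Comparison: this road is stronger on C8 control. The chosen plan is stronger on step count and on having the full oxygenation pattern of ring A present from compound 1.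

Key step: step 5

Assumption: TADDOL is trans-2,2-dimethyl-α,α,α',α'-tetraphenyl-1,3-dioxolane-4,5-dimethanol. The ligand enantiomer is chosen so that its titanium complex leaves the Cα-Si face of the chelated imide 10 open; face shielding is assumed by analogy with enoyl-oxazolidinone Diels–Alder reactions.

## Route

Step 1
Reactants: 1 4-benzyloxy-3,5-dimethoxybenzaldehyde
Product: 2 4-benzyloxy-2-bromo-3,5-dimethoxybenzaldehyde
Conditions: NBS (1.05 equiv), MeCN, rt, dark
Reagents that add atoms: N-bromosuccinimide, O=C1CCC(=O)N1Br
Why: Electrophilic aromatic bromination; the only free positions of 1 (C2 and C6) are equivalent and each is ortho and para to a methoxy group, so monobromination can give only 2, and the unactivated benzyl ring does not compete.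

Step 2
Reactants: 3 (4-benzyloxy-3-methoxyphenyl)methanol
Product: 4 1-benzyloxy-4-(chloromethyl)-2-methoxybenzene
Conditions: SOCl2, CH2Cl2, 0 °C to rt
Reagents that add atoms: thionyl chloride, O=S(Cl)Cl
Why: Chlorination of a primary benzylic alcohol through its chlorosulfite; the electron-rich chloride is used directly after evaporation.

Step 3
Reactants: 4 1-benzyloxy-4-(chloromethyl)-2-methoxybenzene; 2 4-benzyloxy-2-bromo-3,5-dimethoxybenzaldehyde
Product: 6 4-benzyloxy-2-(4-benzyloxy-3-methoxybenzyl)-3,5-dimethoxybenzaldehyde, via benzylzinc chloride 5 (not isolated)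
Conditions: Zn dust, LiCl, THF, rt; then 2, Pd(OAc)2 (2 mol%), SPhos (4 mol%), THF, rt to 50 °C
Reagents that add atoms: none
Why: LiCl-assisted zinc insertion into the benzylic chloride gives 5 with little homocoupling, and Negishi cross-coupling (oxidative addition of the aryl bromide to zerovalent palladium, transmetallation, reductive elimination) forms the C2–C7' bond. The bulky biarylphosphine handles the di-ortho-substituted bromide, and the catalysed coupling is expected to outrun addition of 5 to the aldehyde.

Step 4
Reactants: 7 oxazolidin-2-one; 8 (E)-but-2-enoyl chloride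
Product: 10 3-[(E)-but-2-enoyl]oxazolidin-2-one, via lithium oxazolidinone salt 9 (not isolated)
Conditions: n-BuLi, THF, −78 °C; then 8, −78 to 0 °C
Reagents that add atoms: none
Why: N-Acylation of the lithiated oxazolidinone by the acid chloride, the standard imide synthesis; the low temperature and the absence of amine base avoid deconjugation and loss of the E geometry.

Step 5
Reactants: 6 4-benzyloxy-2-(4-benzyloxy-3-methoxybenzyl)-3,5-dimethoxybenzaldehyde; 10 3-[(E)-but-2-enoyl]oxazolidin-2-one
Product: 12 3-{[(1R,2R,3S,4R)-6-benzyloxy-4-(4-benzyloxy-3-methoxyphenyl)-1-hydroxy-5,7-dimethoxy-3-methyl-1,2,3,4-tetrahydronaphthalen-2-yl]carbonyl}oxazolidin-2-one, via outward photodienol 11 (not isolated)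
Conditions: hν (366 nm), Ti(OiPr)4 (1.2 equiv), TADDOL (1.3 equiv, enantiomer giving (1R,2R,3S,4R)-12), 4 Å MS, degassed toluene, 0 °C; aqueous work-up
Reagents that add atoms: none
Why: Excitation of the aldehyde and 1,5-hydrogen transfer from the doubly benzylic C7' methylene give the hydroxy-ortho-quinodimethane 11; the isomer with the hydroxyl turned inward reverts by a fast hydrogen shift and an inward aryl group would collide with C7, so the long-lived dienol has both groups outward (E at the enol; the benzylidene is Z by the sequence rule only because the C3 methoxy outranks C1). The dienol oxygen exchanges onto the Ti(TADDOLate) centre that also chelates the s-cis imide 10, and ring B closes by a concerted, suprafacial, intermolecular (4+2) cycloaddition across C7 and C7', driven by re-aromatisation of ring A; the closest known reaction type is the titanium-alkoxide-promoted photoenolisation/Diels–Alder reaction of ortho-alkylbenzaldehydes, combined with TADDOLate-mediated Diels–Alder reactions of enoyl oxazolidinones. Regiochemistry: the oxygen donor places the larger HOMO coefficient on C7', which bonds to the β-carbon (C8'), and the titanium bridge between dienol oxygen and imide holds C7 next to the α-carbon (C8). C7 and C8: the endo, metal-bridged transition state places hydroxyl and acyl group cis; both centres are removed later. C7': the outward aryl group ends up cis to the hydroxyl and to the endo acyl group. C8': the E geometry of 10 is transferred, so the methyl is trans to the acyl group and therefore trans to the aryl group, the 7',8'-trans relationship of the target. Absolute configuration: the chosen ligand enantiomer is expected to block the Cα-Re face of the chelated imide, so the diene adds to the Cα-Si/Cβ-Re face, giving 7'R and the C8' arrangement of the target (written 8'S in 12 only because the acyl group changes the priorities). The step needs regio-, endo- and face-selectivity together; the first two are secured by the dienol hydroxyl and the titanium template, the third by the ligand.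

Step 6
Reactants: 12 3-{[(1R,2R,3S,4R)-6-benzyloxy-4-(4-benzyloxy-3-methoxyphenyl)-1-hydroxy-5,7-dimethoxy-3-methyl-1,2,3,4-tetrahydronaphthalen-2-yl]carbonyl}oxazolidin-2-one
Product: 13 3-{[(3S,4R)-6-benzyloxy-4-(4-benzyloxy-3-methoxyphenyl)-5,7-dimethoxy-3-methyl-3,4-dihydronaphthalen-2-yl]carbonyl}oxazolidin-2-one
Conditions: p-TsOH·H2O (10 mol%), toluene, 60 °C
Reagents that add atoms: none
Why: Acid-catalysed E1 dehydration; the C7 cation is benzylic and para to the C4 benzyloxy group, and loss of the only β-proton (the acidic C8–H) gives the alkene conjugated with ring A and the imide. C7' and C8' take no part.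

Step 7
Reactants: 13 3-{[(3S,4R)-6-benzyloxy-4-(4-benzyloxy-3-methoxyphenyl)-5,7-dimethoxy-3-methyl-3,4-dihydronaphthalen-2-yl]carbonyl}oxazolidin-2-one
Product: 15 [(3S,4R)-6-benzyloxy-4-(4-benzyloxy-3-methoxyphenyl)-5,7-dimethoxy-3-methyl-3,4-dihydronaphthalen-2-yl]methanol, via enal 14 (not isolated)
Conditions: NaBH4, THF/H2O (4:1), 0 °C to rt
Reagents that add atoms: none
Why: Reductive cleavage of the N-acyl oxazolidinone by borohydride: hydride adds to the exocyclic carbonyl, the hemiaminal collapses to enal 14, and 14 is reduced in the 1,2-sense. Conjugate reduction is disfavoured because the β-carbon (C7) is part of an electron-rich styrene and the alkene is trisubstituted.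

Step 8
Reactants: 15 [(3S,4R)-6-benzyloxy-4-(4-benzyloxy-3-methoxyphenyl)-5,7-dimethoxy-3-methyl-3,4-dihydronaphthalen-2-yl]methanol
Product: 17 (1R,2S)-7-benzyloxy-1-(4-benzyloxy-3-methoxyphenyl)-6,8-dimethoxy-2,3-dimethyl-1,2-dihydronaphthalene, via allylic mesylate 16 (not isolated)
Conditions: Ms2O, Et3N, THF, −20 °C; then LiEt3BH (4 equiv), −20 °C to rt
Reagents that add atoms: none
Why: One-pot deoxygenation of a primary allylic alcohol by sulfonylation and SN2 hydride displacement with the triethylborohydride. An SN2' pathway would give the exocyclic-methylene isomer, which converges on the same product in step 9.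

Step 9
Reactants: 17 (1R,2S)-7-benzyloxy-1-(4-benzyloxy-3-methoxyphenyl)-6,8-dimethoxy-2,3-dimethyl-1,2-dihydronaphthalene
Product: 18 (-)-(7'R,8R,8'R)-4,4'-dihydroxy-3,3',5-trimethoxy-2,7'-cyclolignan
Conditions: H2 (1 atm), 10% Pd/C, EtOAc/EtOH, rt
Reagents that add atoms: none
Why: Heterogeneous hydrogenation of the styrenic alkene with concurrent hydrogenolysis of both benzyl ethers. In the half-chair of 17 the C7' aryl is pseudoaxial (peri C3 methoxy) and the trans C8' methyl is therefore axial on the opposite face, directly beside C8, so hydrogen should be delivered to C8 anti to that methyl, placing C9 cis to C9' (8R).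

## Compound list

1 | 4-benzyloxy-3,5-dimethoxybenzaldehyde | COc1cc(C=O)cc(OC)c1OCc1ccccc1 | starting material
2 | 4-benzyloxy-2-bromo-3,5-dimethoxybenzaldehyde | COc1cc(C=O)c(Br)c(OC)c1OCc1ccccc1 | intermediate
3 | (4-benzyloxy-3-methoxyphenyl)methanol | COc1cc(CO)ccc1OCc1ccccc1 | starting material
4 | 1-benzyloxy-4-(chloromethyl)-2-methoxybenzene | COc1cc(CCl)ccc1OCc1ccccc1 | intermediate
5 | (4-benzyloxy-3-methoxybenzyl)zinc chloride | COc1cc(C[Zn]Cl)ccc1OCc1ccccc1 | intermediate
6 | 4-benzyloxy-2-(4-benzyloxy-3-methoxybenzyl)-3,5-dimethoxybenzaldehyde | COc1cc(Cc2c(C=O)cc(OC)c(OCc3ccccc3)c2OC)ccc1OCc1ccccc1 | intermediate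
7 | oxazolidin-2-one | O=C1NCCO1 | starting material
8 | (E)-but-2-enoyl chloride | C/C=C/C(Cl)=O | starting material
9 | lithium 2-oxooxazolidin-3-ide | [Li]N1CCOC1=O | intermediate
10 | 3-[(E)-but-2-enoyl]oxazolidin-2-one | C/C=C/C(=O)N1CCOC1=O | intermediate
11 | (E)-[(6Z)-4-benzyloxy-6-(4-benzyloxy-3-methoxybenzylidene)-3,5-dimethoxycyclohexa-2,4-dien-1-ylidene]methanol (photodienol, hydroxyl and aryl both outward) | COC1=CC(=C/O)\C(=C\c2ccc(OCc3ccccc3)c(OC)c2)C(OC)=C1OCc1ccccc1 | intermediate
12 | 3-{[(1R,2R,3S,4R)-6-benzyloxy-4-(4-benzyloxy-3-methoxyphenyl)-1-hydroxy-5,7-dimethoxy-3-methyl-1,2,3,4-tetrahydronaphthalen-2-yl]carbonyl}oxazolidin-2-one (lignan numbering 7R,8R,7'R,8'S; C7 hydroxyl, C8 acyl and C7' aryl all cis, C8' methyl trans) | COc1cc([C@@H]2c3c(cc(OC)c(OCc4ccccc4)c3OC)[C@H](O)[C@H](C(=O)N3CCOC3=O)[C@H]2C)ccc1OCc1ccccc1 | intermediate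
13 | 3-{[(3S,4R)-6-benzyloxy-4-(4-benzyloxy-3-methoxyphenyl)-5,7-dimethoxy-3-methyl-3,4-dihydronaphthalen-2-yl]carbonyl}oxazolidin-2-one | COc1cc([C@@H]2c3c(cc(OC)c(OCc4ccccc4)c3OC)C=C(C(=O)N3CCOC3=O)[C@H]2C)ccc1OCc1ccccc1 | intermediate
14 | (3S,4R)-6-benzyloxy-4-(4-benzyloxy-3-methoxyphenyl)-5,7-dimethoxy-3-methyl-3,4-dihydronaphthalene-2-carbaldehyde | COc1cc([C@@H]2c3c(cc(OC)c(OCc4ccccc4)c3OC)C=C(C=O)[C@H]2C)ccc1OCc1ccccc1 | intermediate
15 | [(3S,4R)-6-benzyloxy-4-(4-benzyloxy-3-methoxyphenyl)-5,7-dimethoxy-3-methyl-3,4-dihydronaphthalen-2-yl]methanol | COc1cc([C@@H]2c3c(cc(OC)c(OCc4ccccc4)c3OC)C=C(CO)[C@H]2C)ccc1OCc1ccccc1 | intermediate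
16 | [(3S,4R)-6-benzyloxy-4-(4-benzyloxy-3-methoxyphenyl)-5,7-dimethoxy-3-methyl-3,4-dihydronaphthalen-2-yl]methyl methanesulfonate | COc1cc([C@@H]2c3c(cc(OC)c(OCc4ccccc4)c3OC)C=C(COS(C)(=O)=O)[C@H]2C)ccc1OCc1ccccc1 | intermediate
17 | (1R,2S)-7-benzyloxy-1-(4-benzyloxy-3-methoxyphenyl)-6,8-dimethoxy-2,3-dimethyl-1,2-dihydronaphthalene | COc1cc([C@@H]2c3c(cc(OC)c(OCc4ccccc4)c3OC)C=C(C)[C@H]2C)ccc1OCc1ccccc1 | intermediate
18 | (-)-(7'R,8R,8'R)-4,4'-dihydroxy-3,3',5-trimethoxy-2,7'-cyclolignan, that is (6R,7R,8R)-8-(4-hydroxy-3-methoxyphenyl)-1,3-dimethoxy-6,7-dimethyl-5,6,7,8-tetrahydronaphthalen-2-ol | COc1cc([C@@H]2c3c(cc(OC)c(O)c3OC)C[C@@H](C)[C@H]2C)ccc1O | target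

## Step count and risks

Total: 9 steps. Longest linear sequence: 7 steps (step 1 or 2, then steps 3, 5, 6, 7, 8, 9).

**Step 5 (key step).**
- What may go wrong: poor facial selectivity, because the shielding model is carried over from ground-state Diels–Alder reactions to a dienol bound to the same metal. Trapping of the dienol by the β-substituted dienophile may also be slow, which lets reversion to 6, four-electron ring closure or oxidation of the dienol compete. Some exo addition is possible.
- Fallback (sets out from 6, returns at 15): replace reagent control by a covalently bound auxiliary. Aldehyde 6 is irradiated with the commercial chiral imide (S)-4-benzyl-3-[(E)-but-2-enoyl]oxazolidin-2-one F1 and achiral Ti(OiPr)4. The benzyl group of the chelated s-cis imide covers the Cα-Re face, so the diene should again add to the Cα-Si face and give the cycloadduct 3-{[(1R,2R,3S,4R)-6-benzyloxy-4-(4-benzyloxy-3-methoxyphenyl)-1-hydroxy-5,7-dimethoxy-3-methyl-1,2,3,4-tetrahydronaphthalen-2-yl]carbonyl}-(4S)-4-benzyloxazolidin-2-one F2, from which any minor diastereomer can be separated. Dehydration as in step 6 gives the unsaturated imide 3-{[(3S,4R)-6-benzyloxy-4-(4-benzyloxy-3-methoxyphenyl)-5,7-dimethoxy-3-methyl-3,4-dihydronaphthalen-2-yl]carbonyl}-(4S)-4-benzyloxazolidin-2-one F3. Borohydride cleavage as in step 7 removes the auxiliary and delivers 15.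

**Step 9.**
- What may go wrong: hydrogen delivery to the wrong face of C8, since the pseudoaxial aryl group also encumbers the face that must be used. Palladium may also migrate the double bond toward C8' before reduction, which would erode both C8 and C8'.
- Fallback (sets out from 13, returns at 18): set C8 by thermodynamic control. Conjugate reduction of 13 with Mg in MeOH, in which the magnesium methoxide formed also turns the imide into the ester, followed by equilibration with NaOMe/MeOH, should give methyl (2R,3S,4R)-6-benzyloxy-4-(4-benzyloxy-3-methoxyphenyl)-5,7-dimethoxy-3-methyl-1,2,3,4-tetrahydronaphthalene-2-carboxylate F4. The ester group prefers the equatorial position cis to the axial C8' methyl, because the epimer would place it 1,3-diaxial to the pseudoaxial aryl group. LiAlH4 reduction gives [(2R,3S,4R)-6-benzyloxy-4-(4-benzyloxy-3-methoxyphenyl)-5,7-dimethoxy-3-methyl-1,2,3,4-tetrahydronaphthalen-2-yl]methanol F5. Mesylation gives its methanesulfonate F6, and LiEt3BH displacement gives (1R,2R,3R)-7-benzyloxy-1-(4-benzyloxy-3-methoxyphenyl)-6,8-dimethoxy-2,3-dimethyl-1,2,3,4-tetrahydronaphthalene F7. Hydrogenolysis (H2, Pd/C) then only has to remove the benzyl groups to reach 18.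

**Step 3.**
- What may go wrong: uncatalysed 1,2-addition of the benzylic zinc reagent to the aldehyde, homocoupling during zinc insertion, and slow oxidative addition at the doubly ortho-substituted bromide.
- Fallback (sets out from 4, returns at 6): change the nucleophile to boron. Palladium-catalysed borylation of 4 (B2pin2, Pd(dba)2, tris(4-methoxyphenyl)phosphine, KOAc, toluene) gives 2-(4-benzyloxy-3-methoxybenzyl)-4,4,5,5-tetramethyl-1,3,2-dioxaborolane F8. Suzuki–Miyaura coupling of F8 with 2 (PdCl2(dppf), Cs2CO3, THF/H2O, 70 °C), which is indifferent to the aldehyde, gives 6.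

**Step 8.**
- What may go wrong: ionisation of the very labile allylic sulfonate (its cation is conjugated with ring A), leading to solvolysis or oligomerisation before hydride arrives, and attack of hydride at C7.
- Fallback (sets out from 15, returns at 17): replace the SN2 displacement by a π-allyl reduction. Acetylation of 15 (Ac2O, pyridine) gives [(3S,4R)-6-benzyloxy-4-(4-benzyloxy-3-methoxyphenyl)-5,7-dimethoxy-3-methyl-3,4-dihydronaphthalen-2-yl]methyl acetate F9. Palladium-catalysed allylic reduction (Pd(PPh3)4, NaBH4, THF) delivers hydride to the less hindered CH2 terminus of the allylpalladium intermediate and returns 17.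

## Further compounds

F1 | step 5 | (S)-4-benzyl-3-[(E)-but-2-enoyl]oxazolidin-2-one | C/C=C/C(=O)N1[C@@H](Cc2ccccc2)COC1=O
F2 | step 5 | 3-{[(1R,2R,3S,4R)-6-benzyloxy-4-(4-benzyloxy-3-methoxyphenyl)-1-hydroxy-5,7-dimethoxy-3-methyl-1,2,3,4-tetrahydronaphthalen-2-yl]carbonyl}-(4S)-4-benzyloxazolidin-2-one | COc1cc([C@@H]2c3c(cc(OC)c(OCc4ccccc4)c3OC)[C@H](O)[C@H](C(=O)N3[C@@H](Cc4ccccc4)COC3=O)[C@H]2C)ccc1OCc1ccccc1
F3 | step 5 | 3-{[(3S,4R)-6-benzyloxy-4-(4-benzyloxy-3-methoxyphenyl)-5,7-dimethoxy-3-methyl-3,4-dihydronaphthalen-2-yl]carbonyl}-(4S)-4-benzyloxazolidin-2-one | COc1cc([C@@H]2c3c(cc(OC)c(OCc4ccccc4)c3OC)C=C(C(=O)N3[C@@H](Cc4ccccc4)COC3=O)[C@H]2C)ccc1OCc1ccccc1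
F4 | step 9 | methyl (2R,3S,4R)-6-benzyloxy-4-(4-benzyloxy-3-methoxyphenyl)-5,7-dimethoxy-3-methyl-1,2,3,4-tetrahydronaphthalene-2-carboxylate | COc1cc([C@@H]2c3c(cc(OC)c(OCc4ccccc4)c3OC)C[C@@H](C(=O)OC)[C@H]2C)ccc1OCc1ccccc1
F5 | step 9 | [(2R,3S,4R)-6-benzyloxy-4-(4-benzyloxy-3-methoxyphenyl)-5,7-dimethoxy-3-methyl-1,2,3,4-tetrahydronaphthalen-2-yl]methanol | COc1cc([C@@H]2c3c(cc(OC)c(OCc4ccccc4)c3OC)C[C@@H](CO)[C@H]2C)ccc1OCc1ccccc1
F6 | step 9 | [(2R,3S,4R)-6-benzyloxy-4-(4-benzyloxy-3-methoxyphenyl)-5,7-dimethoxy-3-methyl-1,2,3,4-tetrahydronaphthalen-2-yl]methyl methanesulfonate | COc1cc([C@@H]2c3c(cc(OC)c(OCc4ccccc4)c3OC)C[C@@H](COS(C)(=O)=O)[C@H]2C)ccc1OCc1ccccc1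
F7 | step 9 | (1R,2R,3R)-7-benzyloxy-1-(4-benzyloxy-3-methoxyphenyl)-6,8-dimethoxy-2,3-dimethyl-1,2,3,4-tetrahydronaphthalene | COc1cc([C@@H]2c3c(cc(OC)c(OCc4ccccc4)c3OC)C[C@@H](C)[C@H]2C)ccc1OCc1ccccc1
F8 | step 3 | 2-(4-benzyloxy-3-methoxybenzyl)-4,4,5,5-tetramethyl-1,3,2-dioxaborolane | COc1cc(CB2OC(C)(C)C(C)(C)O2)ccc1OCc1ccccc1
F9 | step 8 | [(3S,4R)-6-benzyloxy-4-(4-benzyloxy-3-methoxyphenyl)-5,7-dimethoxy-3-methyl-3,4-dihydronaphthalen-2-yl]methyl acetate | COc1cc([C@@H]2c3c(cc(OC)c(OCc4ccccc4)c3OC)C=C(COC(C)=O)[C@H]2C)ccc1OCc1ccccc1
A1 | alternative 1 | [trans-5-({[(E)-3-(4-hydroxy-3,5-dimethoxyphenyl)prop-2-enoyl]oxy}methyl)-2,2-dimethyl-1,3-dioxolan-4-yl]methyl (E)-3-(4-hydroxy-3-methoxyphenyl)prop-2-enoate (tethered sinapate–ferulate diester; the SMILES of A1 and A2 omit the configuration of the tether) | COc1cc(/C=C/C(=O)OCC2OC(C)(C)OC2COC(=O)/C=C/c2cc(OC)c(O)c(OC)c2)ccc1O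
A2 | alternative 1 | 1-aryl-1,2-dihydronaphthalene-2,3-dicarboxylate held as a ten-membered dilactone on the trans-dioxolane tether | COc1cc([C@@H]2c3c(cc(OC)c(O)c3OC)C=C3C(=O)OCC4OC(C)(C)OC4COC(=O)[C@@H]23)ccc1O
A3 | alternative 2 | 2-[5-bromo-3-(4-benzyloxy-3-methoxyphenyl)-1,2-dimethylpent-4-ynyl-methyl]-4-methoxyfuran, open-chain furyl bromoalkyne with C8, C8' and C7' preset | COc1coc(C[C@@H](C)[C@@H](C)[C@@H](C#CBr)c2ccc(OCc3ccccc3)c(OC)c2)c1
A4 | alternative 2 | tetralin with C4 hydroxyl, C5 methoxy and bromine on C3, ring C as benzyl ether | COc1cc([C@@H]2c3c(cc(OC)c(O)c3Br)C[C@@H](C)[C@H]2C)ccc1OCc1ccccc1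
A5 | alternative 3 | 2-diazo-1-[3-aryl-4,5-dimethylcyclohex-1-en-1-yl]ethanone, aryl = 3-methoxy-4-(triisopropylsilyloxy)phenyl | [N-]=[N+]=CC(=O)C1=C[C@@H](c2ccc(O[Si](C(C)C)(C(C)C)C(C)C)c(OC)c2)[C@H](C)[C@H](C)C1
A6 | alternative 3 | methoxyethyne | C#COC
A7 | alternative 3 | tetralin with C3 hydroxyl and C5 methoxy, C4 unsubstituted, ring C as triisopropylsilyl ether | COc1cc([C@@H]2c3c(cc(OC)cc3O)C[C@@H](C)[C@H]2C)ccc1O[Si](C(C)C)(C(C)C)C(C)C
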